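**Retrosynthetic overview**
1. Furan (first ring): the 3-substituted furan is traced to the head 1,3-diene of (E)-β-farnesene 1, through bis-boronate 2, (Z)-ene-1,4-diol 3 and lactol 4, to dendrolasin 5 (oxidative cyclodehydration of the 1,4-dioxygenated head isoprene unit).
2. C15–C16: allyl–alkyl bond between bromide 7 (from 5 through 6, SeO2 on the E-methyl) and the C5 Grignard reagent 11 made from (S)-2-methylbutane-1,4-diol 8 (through 9 and 10); this gives chloride 12 and brings C18.
3. Tetronic acid (second ring): C20–C21 acylation of diethyl oxalpropionate 13 (as enolate 14) by the Grignard reagent 15 of 12 gives the open-chain 2-methyl-3,4-dioxo ester 16; enol lactonisation gives 17.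
4. Enol ester and C20=C21 geometry: 17 + palmitoyl chloride 18 gives the 20Z ester 19; Z-to-E photoisomerisation gives 20.

Assumption: the SMILES is read literally (18S, 7E, 12E, and the side chain trans to the ring oxygen across C20=C21, i.e. 20E); variabilin numbering is used for atom labels (C1–C4 furan, C21–C24 lactone carbons, C25 its methyl).

**Route**

Step 1
Reactants: 1 (E)-β-farnesene
Product: 3 (2Z)-2-[(3E)-4,8-dimethylnona-3,7-dien-1-yl]but-2-ene-1,4-diol, via bis-boronate 2 (not isolated)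
Conditions: Pt(PPh3)4 (3 mol %), B2pin2 (1.05 equiv), toluene, 80 °C; then 3 M NaOH, 30% H2O2, THF, 0 °C to rt
Reagents that add atoms: bis(pinacolato)diboron CC1(C)OB(OC1(C)C)B1OC(C)(C)C(C)(C)O1 (stays only in 2); hydrogen peroxide OO
Why: Platinum-catalysed 1,4-diboration of a 2-substituted 1,3-diene goes through a π-allyl intermediate, leaves the isolated trisubstituted alkenes alone and puts the two CH2B groups cis; stereoretentive C–B oxidation then gives the (Z)-ene-1,4-diol.

Step 2
Reactants: 3 (2Z)-2-[(3E)-4,8-dimethylnona-3,7-dien-1-yl]but-2-ene-1,4-diol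
Product: 5 dendrolasin 3-[(3E)-4,8-dimethylnona-3,7-dien-1-yl]furan, via lactol 4 (not isolated)
Conditions: [C5H5NH][CrO3Cl] (2.5 equiv), 4 Å MS, CH2Cl2, rt
Reagents that add atoms: none
Why: Chlorochromate oxidation of a (Z)-2-ene-1,4-diol gives the 4-hydroxy-enal, which closes to the 2,5-dihydrofuran-2-ol and loses water under the mildly acidic conditions (oxidative cyclodehydration to a 3-substituted furan); both regiochemical modes of oxidation give the same furan.

Step 3
Reactants: 5 dendrolasin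
Product: 6 neotorreyol (2E,6E)-9-(furan-3-yl)-2,6-dimethylnona-2,6-dien-1-ol
Conditions: SeO2 (0.3 equiv), t-BuOOH (2.5 equiv), salicylic acid (0.1 equiv), CH2Cl2, 0 °C to rt
Reagents that add atoms: selenium dioxide O=[Se]=O; tert-butyl hydroperoxide CC(C)(C)OO
Why: Sharpless-type SeO2/t-BuOOH allylic oxidation (ene reaction, then [2,3]-sigmatropic shift) attacks the E-methyl of the terminal isopropylidene group, which fixes the 12E geometry; the furan is tolerated.

Step 4
Reactants: 6 neotorreyol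
Product: 7 3-[(3E,7E)-9-bromo-4,8-dimethylnona-3,7-dien-1-yl]furan
Conditions: CBr4 (1.2 equiv), PPh3 (1.25 equiv), CH2Cl2, 0 °C; used crude
Reagents that add atoms: carbon tetrabromide BrC(Br)(Br)Br
Why: Appel bromination is neutral, so the acid-sensitive furan survives and the primary allylic bromide forms without allylic transposition or loss of E geometry.

Step 5
Reactants: 8 (2S)-2-methylbutane-1,4-diol
Product: 9 (2S)-1,4-dichloro-2-methylbutane
Conditions: SOCl2 (2.5 equiv), pyridine (2.2 equiv), CH2Cl2, 0 °C then 40 °C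
Reagents that add atoms: thionyl chloride O=S(Cl)Cl
Why: Chlorodehydroxylation through the bis-chlorosulfite with SN2 attack of chloride at the two primary carbons; the stereocentre is not a reacting atom.

Step 6
Reactants: 9 (2S)-1,4-dichloro-2-methylbutane
Product: 10 (2S)-1-chloro-4-iodo-2-methylbutane
Conditions: NaI (0.9 equiv), 2-butanone, 80 °C; distillation
Reagents that add atoms: sodium iodide [Na+].[I-]
Why: Finkelstein exchange is an SN2 reaction and is about twenty times faster at the unbranched CH2Cl (C16) than at the β-branched CH2Cl (C20); NaCl precipitation drives it.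

Step 7
Reactants: 10 (2S)-1-chloro-4-iodo-2-methylbutane; 7 3-[(3E,7E)-9-bromo-4,8-dimethylnona-3,7-dien-1-yl]furan
Product: 12 3-[(3E,7E,12S)-13-chloro-4,8,12-trimethyltrideca-3,7-dien-1-yl]furan, via Grignard reagent 11 (not isolated)
Conditions: 10 (1.3 equiv), Mg, Et2O, 0 °C to rt; then 7, Li2CuCl4 (5 mol %), THF, −78 to 0 °C
Reagents that add atoms: magnesium [Mg] (stays only in 11)
Why: Kochi-type Li2CuCl4-catalysed coupling of an alkylmagnesium halide with a primary allylic bromide goes mainly at the α-carbon with retention of the E-alkene; the alkyl chloride is inert, and C18 (S, from 8) is remote from the reacting carbons.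

Step 8
Reactants: 12 3-[(3E,7E,12S)-13-chloro-4,8,12-trimethyltrideca-3,7-dien-1-yl]furan; 13 diethyl oxalpropionate (diethyl 2-methyl-3-oxobutanedioate)
Product: 17 (5Z)-5-[(2S,6E,10E)-13-(furan-3-yl)-2,6,10-trimethyltrideca-6,10-dien-1-ylidene]-4-hydroxy-3-methylfuran-2(5H)-one, via sodium enolate 14 (not isolated), via Grignard reagent 15 (not isolated), via dioxo ester 16 (not isolated)
Conditions: 13 (1.5 equiv), NaH (1.5 equiv), THF, 0 °C; 12, Mg, BrCH2CH2Br (cat.), THF, 65 °C, then added to the enolate at −78 to 0 °C; 1 M HCl; then PPTS (0.2 equiv), toluene, 80 °C, 4 Å MS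
Reagents that add atoms: magnesium [Mg] (stays only in 15); sodium hydride [Na+].[H-] (sodium stays only in 14)
Why: Proposed new method: in enolate 14 the C24 ester is part of the delocalised anion and inert, so the Grignard reagent can only attack the oxalyl ester (C21), and the magnesium-chelated tetrahedral adduct next to the enolate oxygen should survive until the acid quench (closest known reaction: mono-addition of Grignard reagents to diethyl oxalate to give α-keto esters); the resulting 2-methyl-3,4-dioxo ester 16 is the open form of the oxidised terminal isoprene unit and closes under mild acid by enol lactonisation (C21 enol oxygen onto C24, loss of ethanol, as 4-oxo acids give 5-ylidenebutenolides) to the thermodynamically preferred 20Z olefin, while the non-enolisable C18 stays S.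

Step 9
Reactants: 17 (5Z)-5-[(2S,6E,10E)-13-(furan-3-yl)-2,6,10-trimethyltrideca-6,10-dien-1-ylidene]-4-hydroxy-3-methylfuran-2(5H)-one; 18 palmitoyl chloride
Product: 19 (2Z)-2-[(2S,6E,10E)-13-(furan-3-yl)-2,6,10-trimethyltrideca-6,10-dien-1-ylidene]-4-methyl-5-oxo-2,5-dihydrofuran-3-yl hexadecanoate
Conditions: 18 (1.1 equiv), Et3N (1.2 equiv), CH2Cl2, 0 °C
Reagents that add atoms: none
Why: O-acylation of a 3-substituted tetronic acid (a vinylogous carboxylic acid) with an acid chloride and a tertiary amine gives the 4-O-acyl enol ester; C3 is blocked, so no C-acylation can follow, and the weak base leaves C18 and the olefins untouched.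

Step 10
Reactants: 19 (2Z)-2-[(2S,6E,10E)-13-(furan-3-yl)-2,6,10-trimethyltrideca-6,10-dien-1-ylidene]-4-methyl-5-oxo-2,5-dihydrofuran-3-yl hexadecanoate
Product: 20 (2E)-2-[(2S,6E,10E)-13-(furan-3-yl)-2,6,10-trimethyltrideca-6,10-dien-1-ylidene]-4-methyl-5-oxo-2,5-dihydrofuran-3-yl hexadecanoate (target CNP0269639.1)
Conditions: [Ir(dF(CF3)ppy)2(dtbbpy)]PF6 (1 mol %), rigorously degassed CH2Cl2, 450 nm LEDs, 20 °C, to the photostationary state; chromatography on AgNO3-impregnated silica, recovered 19 re-irradiated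
Reagents that add atoms: none
Why: Proposed new method: triplet energy transfer to the planar 20Z dienyl-lactone chromophore gives a twisted C20–C21 triplet that relaxes to both isomers, while the 20E isomer, pushed out of planarity by the clash between the C18 branch and the palmitoyloxy group, should be sensitised less efficiently and accumulate (closest known reactions: visible-light energy-transfer geometric isomerisation of conjugated alkenes and UV Z/E isomerisation of 5-ylidenebutenolides); the isolated trisubstituted alkenes and the furan lie well above the sensitiser triplet energy, oxygen is excluded to protect the furan, and C18 is not touched.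

**Compound list**
1 | (E)-β-farnesene, (6E)-7,11-dimethyl-3-methylidenedodeca-1,6,10-triene | C=CC(=C)CC/C=C(\C)CCC=C(C)C | starting material
2 | (2E)-2-[(3E)-4,8-dimethylnona-3,7-dien-1-yl]but-2-ene-1,4-diyl bis(pinacolboronate), the two CH2B groups cis | CC1(C)OB(C/C=C(\CB2OC(C)(C)C(C)(C)O2)CC/C=C(\C)CCC=C(C)C)OC1(C)C | intermediate
3 | (2Z)-2-[(3E)-4,8-dimethylnona-3,7-dien-1-yl]but-2-ene-1,4-diol | OC/C=C(\CO)CC/C=C(\C)CCC=C(C)C | intermediate
4 | 4-[(3E)-4,8-dimethylnona-3,7-dien-1-yl]-2,5-dihydrofuran-2-ol (lactol, racemic at C2) | OC1OCC(CC/C=C(\C)CCC=C(C)C)=C1 | intermediate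
5 | dendrolasin, 3-[(3E)-4,8-dimethylnona-3,7-dien-1-yl]furan | CC(C)=CCC/C(C)=C/CCc1ccoc1 | intermediate
6 | neotorreyol, (2E,6E)-9-(furan-3-yl)-2,6-dimethylnona-2,6-dien-1-ol | OC/C(C)=C/CC/C(C)=C/CCc1ccoc1 | intermediate
7 | 3-[(3E,7E)-9-bromo-4,8-dimethylnona-3,7-dien-1-yl]furan | BrC/C(C)=C/CC/C(C)=C/CCc1ccoc1 | intermediate
8 | (2S)-2-methylbutane-1,4-diol | OC[C@@H](C)CCO | starting material
9 | (2S)-1,4-dichloro-2-methylbutane | ClC[C@@H](C)CCCl | intermediate
10 | (2S)-1-chloro-4-iodo-2-methylbutane | ClC[C@@H](C)CCI | intermediate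
11 | [(3S)-4-chloro-3-methylbutyl]magnesium iodide | ClC[C@@H](C)CC[Mg]I | intermediate
12 | 3-[(3E,7E,12S)-13-chloro-4,8,12-trimethyltrideca-3,7-dien-1-yl]furan | ClC[C@@H](C)CCC/C(C)=C/CC/C(C)=C/CCc1ccoc1 | intermediate
13 | diethyl oxalpropionate (diethyl 2-methyl-3-oxobutanedioate) | CCOC(=O)C(=O)C(C)C(=O)OCC | starting material
14 | sodium enolate of 13 (sodium 1,4-diethoxy-3-methyl-1,4-dioxobut-2-en-2-olate) | [Na+].CCOC(=O)C([O-])=C(C)C(=O)OCC | intermediate
15 | [(2S,6E,10E)-13-(furan-3-yl)-2,6,10-trimethyltrideca-6,10-dien-1-yl]magnesium chloride | Cl[Mg]C[C@@H](C)CCC/C(C)=C/CC/C(C)=C/CCc1ccoc1 | intermediate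
16 | ethyl (6S,10E,14E)-17-(furan-3-yl)-2,6,10,14-tetramethyl-3,4-dioxoheptadeca-10,14-dienoate (C2 not defined, enolised) | CCOC(=O)C(C)C(=O)C(=O)C[C@@H](C)CCC/C(C)=C/CC/C(C)=C/CCc1ccoc1 | intermediate
17 | (5Z)-5-[(2S,6E,10E)-13-(furan-3-yl)-2,6,10-trimethyltrideca-6,10-dien-1-ylidene]-4-hydroxy-3-methylfuran-2(5H)-one | OC1=C(C)C(=O)O\C1=C/[C@@H](C)CCC/C(C)=C/CC/C(C)=C/CCc1ccoc1 | intermediate
18 | palmitoyl chloride (hexadecanoyl chloride) | CCCCCCCCCCCCCCCC(=O)Cl | starting material
19 | (2Z)-2-[(2S,6E,10E)-13-(furan-3-yl)-2,6,10-trimethyltrideca-6,10-dien-1-ylidene]-4-methyl-5-oxo-2,5-dihydrofuran-3-yl hexadecanoate | CCCCCCCCCCCCCCCC(=O)OC1=C(C)C(=O)O\C1=C/[C@@H](C)CCC/C(C)=C/CC/C(C)=C/CCc1ccoc1 | intermediate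
20 | (2E)-2-[(2S,6E,10E)-13-(furan-3-yl)-2,6,10-trimethyltrideca-6,10-dien-1-ylidene]-4-methyl-5-oxo-2,5-dihydrofuran-3-yl hexadecanoate | CCCCCCCCCCCCCCCC(=O)OC1=C(C)C(=O)O/C1=C/[C@@H](C)CCC/C(C)=C/CC/C(C)=C/CCc1ccoc1 | target

**Step count and risks**
Total steps: 10. Longest linear sequence: 8 (steps 1, 2, 3, 4, 7, 8, 9, 10 from 1).

Steps most likely to fail:

- Step 8 (the mono-acylation may over-add or pick the wrong ester, and the acid lactonisation has to spare the furan). The fallback sets out from 12 and comes back at 17. The Grignard reagent 15 made from 12 is added to excess diethyl oxalate (THF, −78 °C) to give the α-keto ester ethyl (4S,8E,12E)-15-(furan-3-yl)-4,8,12-trimethyl-2-oxopentadeca-8,12-dienoate F1. Its enol is acylated with propanoyl chloride, Et3N and DMAP to give the enol ester ethyl (2Z,4S,8E,12E)-15-(furan-3-yl)-4,8,12-trimethyl-2-(propanoyloxy)pentadeca-2,8,12-trienoate F2. LiN(SiMe3)2 (2.2 equiv, THF, −78 to 0 °C) then closes the ring by a Dieckmann condensation (C22–C23 bond) to 17.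

- Step 10 (the photostationary mixture may stay poor in the E isomer, and the enol ester or furan may suffer). The fallback sets out from 12 and comes back at 20, and it fixes the olefin geometry before the ring exists. The Grignard reagent 15 is treated with B(OMe)3 and then NaOH/H2O2 to give (2S,6E,10E)-13-(furan-3-yl)-2,6,10-trimethyltrideca-6,10-dien-1-ol F3. Dess–Martin periodinane (NaHCO3, CH2Cl2, 0 °C) gives (2S,6E,10E)-13-(furan-3-yl)-2,6,10-trimethyltrideca-6,10-dienal F4. A Still–Gennari-type olefination with methyl 2-[bis(2,2,2-trifluoroethoxy)phosphoryl]-2-(propanoyloxy)acetate (KN(SiMe3)2, 18-crown-6, THF, −78 °C) is expected to place the chain cis to the ester, giving methyl (2E,4S,8E,12E)-15-(furan-3-yl)-4,8,12-trimethyl-2-(propanoyloxy)pentadeca-2,8,12-trienoate F5. LiN(SiMe3)2 then closes the ring with that geometry kept, giving (5E)-5-[(2S,6E,10E)-13-(furan-3-yl)-2,6,10-trimethyltrideca-6,10-dien-1-ylidene]-4-hydroxy-3-methylfuran-2(5H)-one F6, and palmitoyl chloride 18 with Et3N gives 20.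

- Step 7 (SN2' attack or E/Z erosion in the allylic coupling). The fallback sets out from 7 and comes back at 12, with the polarity at C15 reversed. PhSO2Na in DMF converts 7 into 3-[(3E,7E)-9-(benzenesulfonyl)-4,8-dimethylnona-3,7-dien-1-yl]furan F7. Deprotonation with n-BuLi (THF, −78 °C) and alkylation with iodide 10 gives 3-[(3E,7E,12S)-9-(benzenesulfonyl)-13-chloro-4,8,12-trimethyltrideca-3,7-dien-1-yl]furan F8. Reductive desulfonylation with [PdCl2(dppp)] (5 mol %) and LiBHEt3 (THF, 0 °C) gives 12.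

**Further compounds**
F1 | step 8 | ethyl (4S,8E,12E)-15-(furan-3-yl)-4,8,12-trimethyl-2-oxopentadeca-8,12-dienoate | CCOC(=O)C(=O)C[C@@H](C)CCC/C(C)=C/CC/C(C)=C/CCc1ccoc1
F2 | step 8 | ethyl (2Z,4S,8E,12E)-15-(furan-3-yl)-4,8,12-trimethyl-2-(propanoyloxy)pentadeca-2,8,12-trienoate | CCOC(=O)/C(OC(=O)CC)=C/[C@@H](C)CCC/C(C)=C/CC/C(C)=C/CCc1ccoc1
F3 | step 10 | (2S,6E,10E)-13-(furan-3-yl)-2,6,10-trimethyltrideca-6,10-dien-1-ol | OC[C@@H](C)CCC/C(C)=C/CC/C(C)=C/CCc1ccoc1
F4 | step 10 | (2S,6E,10E)-13-(furan-3-yl)-2,6,10-trimethyltrideca-6,10-dienal | O=C[C@@H](C)CCC/C(C)=C/CC/C(C)=C/CCc1ccoc1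
F5 | step 10 | methyl (2E,4S,8E,12E)-15-(furan-3-yl)-4,8,12-trimethyl-2-(propanoyloxy)pentadeca-2,8,12-trienoate | COC(=O)/C(OC(=O)CC)=C\[C@@H](C)CCC/C(C)=C/CC/C(C)=C/CCc1ccoc1
F6 | step 10 | (5E)-5-[(2S,6E,10E)-13-(furan-3-yl)-2,6,10-trimethyltrideca-6,10-dien-1-ylidene]-4-hydroxy-3-methylfuran-2(5H)-one | OC1=C(C)C(=O)O/C1=C/[C@@H](C)CCC/C(C)=C/CC/C(C)=C/CCc1ccoc1
F7 | step 7 | 3-[(3E,7E)-9-(benzenesulfonyl)-4,8-dimethylnona-3,7-dien-1-yl]furan | O=S(=O)(C/C(C)=C/CC/C(C)=C/CCc1ccoc1)c1ccccc1
F8 | step 7 | 3-[(3E,7E,12S)-9-(benzenesulfonyl)-13-chloro-4,8,12-trimethyltrideca-3,7-dien-1-yl]furan (both C9 epimers) | ClC[C@@H](C)CCC(/C(C)=C/CC/C(C)=C/CCc1ccoc1)S(=O)(=O)c1ccccc1
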